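In a closed vessel at constant volume and temperature, mono adduct builds up from substrate and reagent and then falls away. Two chemists dispute how far it falls in 12 h.

| setting | birch | ash | epsilon | delta | theta | zeta |
|---|---|---|---|---|---|---|
| substrate | 0.74 M | 1.7 M | 1.1 M | 1.1 M | 1.1 M | 1.1 M |
| reagent | 1.32 M | 1.32 M | 1.32 M | 1.32 M | 1.32 M | 1.32 M |
| temperature | 90 °C | 118 °C | 140 °C | 110 °C | 95 °C | 125 °C |
| remark | run made earlier | run made earlier |  |  |  |  |
| time |  |  | 12 h | 12 h | 12 h | 12 h |

| run | time / h | mono adduct / % | substrate / % |
|---|---|---|---|
| birch | 25.0 | 18 | 4 |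
| birch | 50.0 | 11 | 1 |
| birch | 72.0 | 13 | 1 |
| birch | 96.0 | 10 | 1 |
| birch | 120 | 9 | 0 |
| birch | 144 | 7 | 2 |
| birch | 192 | 8 | 0 |
| ash | 2.50 | 20 | 39 |
| ash | 6.00 | 17 | 38 |
| ash | 12.0 | 14 | 42 |
| ash | 20.0 | 7 | 41 |
| ash | 25.0 | 6 | 39 |
| ash | 40.0 | 5 | 42 |

(readings scatter by 1.5 percentage points)

- the best flask by amount of mono adduct, in percent of the substrate charged; "all alike" if 1.5 percentage points covers them all (epsilon / delta / theta / zeta / all alike)
- amount of mono adduct at the end, in percent of the substrate charged, epsilon
- amount of mono adduct at the end, in percent of the substrate charged, delta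
- amount of mono adduct at the end, in percent of the substrate charged, theta
- amount of mono adduct at the end, in percent of the substrate charged, zeta

The first chemist reads a floor: mono adduct ends at 8% in birch and 5% in ash, so the hot flasks should come to rest near those values.

The second chemist treats the peak as the large quantity and reckons the loss as a correction to it. In ash, substrate reads 39% at 2.50 h and 42% at 40.0 h, so making has stopped there, yet mono adduct drops from 20% to 6% by 25.0 h. The tail constant k, here 0.0535 h⁻¹ at 118 °C, is the fraction of mono adduct lost per hour once making has stopped. Birch is no clean tail: substrate still reads 4% at 25.0 h, and reagent was charged in excess of substrate, so the slope of its readings from 25.0 h to 192 h, 0.00486 h⁻¹ at 90 °C, is a rough stand-in for k and not k itself. Taking it as k all the same, k grows by a factor of e for every 11.7 K of heating, a rough figure that carries this doubt as well as the scatter of the readings.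

The first chemist objects that the tail, run from 20% to 40.0 h in ash, gives 2.69%, while the reading is 5%. But that gap of 2.3 percentage points stands against a scatter of 1.5 points, which leaves the question open, so a new flask has to choose.

Epsilon can choose. There k reaches 0.353 h⁻¹, so the lifetime 1/k is 2.83 h, shorter than the 12 h of the run. My own reckoning, on the second chemist's side, starts from the 20% of ash and leaves 0.289% in epsilon, well under any floor. The views do not part in theta: with k at 0.00745 h⁻¹, that flask keeps 91.4% of its peak, more than delta, zeta or epsilon keep. Theta is therefore best on either view, and it is the region where the floor view costs nothing.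

The forecast, from the side where mono adduct “decays slowly toward a floor”, gives 7% for epsilon, 16% for delta, 24% for theta and 10% for zeta, and names theta best.

Epsilon ends at 0.240% of mono adduct, under the first chemist's floor, zeta ends at 6.61%, delta at 17.4%, and theta leads with 23.7%.

    reagent + mono adduct → double product + by-product (k = 0.608 M⁻¹ h⁻¹, Ea = 90.0 kJ mol⁻¹)
    substrate + reagent → mono adduct + by-product (k = 0.549 M⁻¹ h⁻¹, Ea = 71.0 kJ mol⁻¹)
    substrate + reagent → other mono adduct + by-product (k = 0.655 M⁻¹ h⁻¹, Ea = 72.0 kJ mol⁻¹)
    mono adduct → over-reaction product (k = 0.0227 h⁻¹, Ea = 122 kJ mol⁻¹)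
    reagent + other mono adduct → double product + by-product (k = 0.996 M⁻¹ h⁻¹, Ea = 82.0 kJ mol⁻¹)
    (constants at 110 °C)

In epsilon the limiting reagent stands at 0% of its charge by 6.00 h, and mono adduct goes from 2.16% then to 0.240% at 12.0 h. In zeta, reagent stands at 0.00647% of its charge by 6.00 h, with 11.8% of mono adduct. The tail constant for that temperature, 0.0975 h⁻¹, carries this to 6.55% at the end, and zeta holds 6.61%.

Readings and results are calculated for substances that don't exist, noise included.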